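**Numbering used throughout.** Atoms: the carbon chain is numbered C1 (CO2H) to C14. The 1,2-dioxane is O1–O2–C3–C4–C5–C6, so ring locants and chain numbers coincide. Ethyl branches sit on C4, C6, C8 and C10. Compounds: 1–17 as in the steps and the compound list; 17 is the target.

## Analysis of the target

The target (C22H38O4) is a chain C1–C14 with ethyl branches on C4, C6, C8 and C10, in which a peroxide bridge O1–O2 joins C6 to C3 and closes a 1,2-dioxane (O1, O2, C3, C4, C5, C6). The ring carries three stereocentres: C3 (S; H and the CH2CO2H arm), C4 (R; H and ethyl) and C6 (S; fully substituted: O1, ethyl, C5, C7). A fourth, C10 (R), lies in the chain beyond the C7=C8 double bond and C9, too far to be relayed from the ring. The C3 arm and the C4 ethyl group are trans, the C3 arm and the C6 dienyl chain are cis and the two ring ethyl groups are cis, so that in the chair the C3 arm and both ring ethyl groups are equatorial and the dienyl chain is axial. The C7=C8 alkene is trisubstituted and (E), but its two C8 substituents (ethyl and C9H2) are almost equal in size, so neither an olefination nor an equilibration can set it; C11=C12 is a plain (E)-disubstituted alkene. Sensitive points are the O–O bond (hydrides, phosphines, low-valent metals, hydrogenation), the tertiary and allylic C6–O1 bond (acid ionisation, allylic shift of oxygen to C8), and the C3–H/β-peroxy acid region (base: Kornblum–DeLaMare cleavage, E1cB ring opening). The hardest feature is C6: it is at once the ketal-level ring atom bonded to O1 and the allylic carbon bonded to C7, so any radical or cation there is delocalised to C8 and a tertiary allylic hydroperoxide cannot be installed stereoselectively by the usual methods. A helpful regularity is that the unit CH2–CH(Et)–CH=CH occurs twice, as C5–C4–C3(=C2 after retro-Michael opening) and as C9–C10–C11=C12, with the same absolute sense at C4 and C10.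

## Retrosynthetic reasoning

**17 ⇒ 16.** The acid is carried as its methyl ester 16. A methyl ester is chosen because the ring-forming step runs in the corresponding alcohol as solvent, so transesterification cannot change the compound.

**16 ⇒ 9 + 13 (C6–C7 bond, key disconnection).** The cut is placed where the ring meets the chain. With C7 removed, C6 is a ketal-level carbon: as the cyclic peroxycarbenium ion 15 (generated from the peroxyketal 9) it is an electrophile, while C7, as the boron-bearing carbon of the alkenyltrifluoroborate 13, is a nucleophile. This cut divides the molecule into two halves of similar size (C1–C6 and C7–C14). It removes the need ever to make a tertiary allylic hydroperoxide. It lets the ring set C6: attack along the axial trajectory on a half-chair whose C3 and C4 substituents are pseudoequatorial gives exactly the target's axial dienyl group. Both C6 epimers of 9 pass through the same planar ion, so they converge. The forward reaction has to ionise the exocyclic C6–OMe bond rather than a ring bond, transfer the alkenyl group through C7 with retention of the (E) geometry, and be faster than proton loss from the cation.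

**9 ⇒ 7 (both C–O bonds of the peroxide).** The peroxyketal 9 opens, by retro-Michael and retro-ketalisation, to the keto enoate 7 and a hydroperoxide donor. Forward, the C6 ketone is perketalised to 8 and the OOH group then closes the ring by 6-exo conjugate addition to C3. Only the C3/C4 relationship has to be controlled here (trans, both equatorial in a chair-like closure); C6 needs no control.

**13 ⇒ 12 ⇒ 11 (C8–ethyl and C7–B bonds).** The (E)-trisubstituted alkene is set by a syn addition across the C7≡C8 triple bond of 11, not by size difference: boron goes to the terminal carbon C7 and ethyl to C8 on the same side, which puts C9 trans to boron and later trans to C6.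

**7 ⇒ 5 + 6, and 11 ⇒ 10; both ⇒ 3.** For the ring half, C1–C2 come from 6 by cross-metathesis with the C3=C alkene of ketone 5, and 5 comes from ester 3 by turning the ester carbon into the C6 ethyl ketone. For the chain half, the same ester 3 is reduced to aldehyde 10 and homologated by one carbon (C7) to alkyne 11. The ester carbon of 3 thus becomes C6 in one half and C8 in the other, and its stereocentre becomes C4 and C10.

**3 ⇒ 2 ⇒ 1.** Ester 3 is the Johnson–Claisen product of allylic alcohol 2, which transfers its carbinol configuration to the new stereocentre and sets the (E)-alkene; 2 comes from enal 1 by one catalytic enantioselective ethyl addition. This is the only reagent-controlled stereocentre in the route. Because both halves come from the same batch of 3, residual minor enantiomer should appear in 16 mostly as a separable diastereomer rather than as the enantiomer.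

## Alternatives that were turned down

**Alternative 1:** (textbook) Disconnection of O2–C3: 6-exo conjugate addition of the C6 hydroperoxide A1 [methyl (2E,4R,6S,7E,10R,11E)-4,6,8,10-tetraethyl-6-hydroperoxytetradeca-2,7,11-trienoate] to its own enoate. It was turned down because A1 cannot be made as a single C6 epimer by short means. Cobalt/silane/O2 hydroperoxidation of a C6 alkene is stereorandom, and since the C6 radical is allylic, oxygen is captured at C8 as well. Acid perhydrolysis of the tertiary allylic alcohol has the same two defects through the allyl cation. Stereospecific perhydrolysis of an epoxide puts the second oxygen on C7 and forces the C7=C8 alkene to be built after the O–O bond (oxidation, alkyne formation, hydrometalation, cross-coupling with low-valent metals next to a peroxide), roughly six extra steps. The closure itself sets only C3.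

**Alternative 2:** Disconnection of both C–O bonds: [4+2] addition of singlet oxygen across C3–C6 of a C3=C4–C5=C6 diene to give the dihydrodioxine A2 [methyl 2-[(3S,6R)-4,6-diethyl-6-[(1E,4R,5E)-2,4-diethylocta-1,5-dien-1-yl]-3,6-dihydro-1,2-dioxin-3-yl]acetate], then saturation of C4=C5. It was turned down on three counts. The diene is part of a conjugated triene (C3 to C8), so a second diene and two trisubstituted alkenes (ene reaction) compete for the oxidant. The trisubstituted C4=C5 bond of A2 would have to be reduced by diimide without touching C7=C8 and C11=C12. Hydrogen would add to A2 anti to the cis C3 and C6 carbon substituents, which puts the C4 ethyl group cis to the C3 arm, the wrong relationship.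

**Alternative 3:** Disconnection of C2–C3: substitution of the C3 peroxyacetal A3 [(3S,5R,6RS)-3,5-diethyl-3-[(1E,4R,5E)-2,4-diethylocta-1,5-dien-1-yl]-6-methoxy-1,2-dioxane, the C3–OMe compound in target numbering] with an acetate enolate equivalent through a C3 peroxycarbenium ion. It was turned down because it leaves the real problem, C6, untouched inside A3. Axial attack next to the equatorial C4 ethyl group would give the 3,4-cis isomer or a mixture, since the neighbouring substituent opposes rather than reinforces the stereoelectronic preference. The Lewis acid would also ionise the tertiary, allylic C6–O1 bond of A3 in competition with the secondary C3–OMe bond.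

Key step: step 10

Remark (assumption): (+)-MIB is taken to deliver ethyl to the Re face of 1, the mirror image of the Si-face delivery established for the (−)-ligand with unsaturated aldehydes. Were the sense the opposite, the antipodal ligand would be used and nothing else changes.

## Steps

Step 1
Reactants: 1 (E)-pent-2-enal
Product: 2 (3R,4E)-hept-4-en-3-ol
Conditions: Et2Zn (1.6 equiv), (+)-MIB [(2R)-3-exo-morpholinoisoborneol, 5 mol %], toluene/hexanes, 0 °C; then 1 M HCl
Reagents that add atoms: diethylzinc (CC[Zn]CC)
Why: Amino-alcohol-catalysed enantioselective addition of a dialkylzinc to an aldehyde; ethyl delivery to the Re face of the (E)-enal should give the (R)-carbinol, the only reagent-controlled stereocentre of the route.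

Step 2
Reactants: 2 (3R,4E)-hept-4-en-3-ol
Product: 3 ethyl (3R,4E)-3-ethylhept-4-enoate
Conditions: MeC(OEt)3 (6 equiv), EtCO2H (5 mol %), 140 °C, ethanol distilled off
Reagents that add atoms: triethyl orthoacetate (CC(OCC)(OCC)OCC)
Why: Johnson–Claisen rearrangement through a chair transition state with the carbinol ethyl group equatorial; this gives the (E)-alkene and transfers the carbinol configuration suprafacially to the new C3 stereocentre, (R), which becomes C4 in one half of the target and C10 in the other.

Step 3
Reactants: 3 ethyl (3R,4E)-3-ethylhept-4-enoate
Product: 5 (5R,6E)-5-ethylnon-6-en-3-one, via Weinreb amide 4 (not isolated)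
Conditions: MeNH(OMe)·HCl (1.5 equiv), iPrMgCl (3.0 equiv), THF, −20 °C; then EtMgBr (1.5 equiv), 0 °C; 1 M HCl
Reagents that add atoms: ethylmagnesium bromide (CC[Mg]Br); N,O-dimethylhydroxylamine hydrochloride (CNOC.Cl)
Why: In-flask Weinreb amidation of the ester by the chloromagnesium amide followed by Grignard addition; the chelated tetrahedral intermediate holds the reaction at the ketone stage, and the stereocentre is β to the carbonyl and cannot enolise. The N-methoxy-N-methylamino group is carried only in 4 and leaves again when the tetrahedral intermediate collapses on work-up, so that of the two reagents only the ethyl group of the Grignard reagent remains in 5.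

Step 4
Reactants: 5 (5R,6E)-5-ethylnon-6-en-3-one; 6 methyl acrylate
Product: 7 methyl (2E,4R)-4-ethyl-6-oxooct-2-enoate
Conditions: 6 (5 equiv), second-generation Hoveyda–Grubbs catalyst RuCl2(H2IMes)(=CH-C6H4-2-OiPr) (5 mol %), 1,4-benzoquinone (10 mol %), CH2Cl2, 40 °C
Reagents that add atoms: none
Why: Olefin cross-metathesis between the internal alkene and an acrylate, which should give the (E)-enoate under thermodynamic control with loss of the propylidene end as but-1-ene; benzoquinone suppresses ruthenium hydride double-bond migration next to the C4 stereocentre, and the ketone is inert.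

Step 5
Reactants: 7 methyl (2E,4R)-4-ethyl-6-oxooct-2-enoate
Product: 9 methyl 2-[(3S,4R,6RS)-4,6-diethyl-6-methoxy-1,2-dioxan-3-yl]acetate, via hydroperoxy ketal 8 (not isolated)
Conditions: urea·H2O2 (5 equiv), Sc(OTf)3 (10 mol %), MeOH, rt; aqueous work-up, crude 8 into CF3CH2OH, Et2NH (0.3 equiv), rt
Reagents that add atoms: urea–hydrogen peroxide adduct (OO.NC(N)=O); methanol (CO)
Why: Lewis-acid-catalysed perketalisation of the C6 ketone gives 8, and the amine then triggers a 6-exo-trig oxa-Michael addition of its OOH group to the enoate, so both C–O bonds of the peroxide are made in one flask; the protic fluoro alcohol protonates the ester enolate before it can attack the O–O bond. C3 is set in a chair-like transition state with the C4 ethyl group and the enoate both equatorial, which should favour the 3,4-trans (3S) isomer; C6 is left as a mixture because step 10 erases it.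

Step 6
Reactants: 3 ethyl (3R,4E)-3-ethylhept-4-enoate
Product: 10 (3R,4E)-3-ethylhept-4-enal
Conditions: iBu2AlH (1.1 equiv), CH2Cl2, −78 °C; MeOH, aq. Rochelle salt
Reagents that add atoms: none
Why: Partial reduction of an ester; the aluminium hemiacetal is stable at −78 °C and releases the aldehyde only on work-up.

Step 7
Reactants: 10 (3R,4E)-3-ethylhept-4-enal
Product: 11 (4R,5E)-4-ethyloct-5-en-1-yne
Conditions: dimethyl (1-diazo-2-oxopropyl)phosphonate (1.3 equiv), K2CO3 (2 equiv), MeOH, 0 °C to rt
Reagents that add atoms: dimethyl (1-diazo-2-oxopropyl)phosphonate (COP(=O)(OC)C(=[N+]=[N-])C(C)=O)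
Why: Ohira–Bestmann homologation adds one carbon (the future C7) and gives the terminal alkyne; the carbon next to the aldehyde is a CH2 group, so the mild base cannot epimerise the stereocentre.

Step 8
Reactants: 11 (4R,5E)-4-ethyloct-5-en-1-yne
Product: 12 2-[(1E,4R,5E)-2,4-diethylocta-1,5-dien-1-yl]-4,4,5,5-tetramethyl-1,3,2-dioxaborolane
Conditions: B2pin2 (1.2 equiv), EtI (3 equiv), CuCl (10 mol %), Xantphos (11 mol %), LiOtBu (1.5 equiv), THF, rt
Reagents that add atoms: bis(pinacolato)diboron (CC1(C)OB(OC1(C)C)B1OC(C)(C)C(C)(C)O1); iodoethane (CCI)
Why: Copper-catalysed alkylboration (formal carboboration) of a terminal alkyne: the boryl copper species adds syn with boron on the terminal carbon, and the alkenylcopper at C8 is then ethylated with retention, so boron and ethyl are cis and C9 is trans to boron, which is the (E) geometry needed; the disubstituted alkene does not react.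

Step 9
Reactants: 12 2-[(1E,4R,5E)-2,4-diethylocta-1,5-dien-1-yl]-4,4,5,5-tetramethyl-1,3,2-dioxaborolane
Product: 13 potassium trifluoro[(1E,4R,5E)-2,4-diethylocta-1,5-dien-1-yl]borate
Conditions: KHF2 (4.5 equiv, aq.), MeOH, rt; evaporation, extraction into hot acetone
Reagents that add atoms: potassium hydrogen difluoride ([K+].[F-].F)
Why: Standard exchange of a pinacol boronate to the trifluoroborate salt; the double bond is not touched, and the salt can be purified by crystallisation.

Step 10
Reactants: 9 methyl 2-[(3S,4R,6RS)-4,6-diethyl-6-methoxy-1,2-dioxan-3-yl]acetate; 13 potassium trifluoro[(1E,4R,5E)-2,4-diethylocta-1,5-dien-1-yl]borate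
Product: 16 methyl 2-[(3S,4R,6S)-4,6-diethyl-6-[(1E,4R,5E)-2,4-diethylocta-1,5-dien-1-yl]-1,2-dioxan-3-yl]acetate, via alkenyldifluoroborane 14 (not isolated), via peroxycarbenium ion 15 (not isolated)
Conditions: 13 (1.5 equiv), BF3·OEt2 (2.5 equiv), CH2Cl2/MeCN (4:1), −40 to 0 °C; aq. NaHCO3
Reagents that add atoms: none
Why: Proposed new method: BF3·OEt2 takes a fluoride from 13 to give the Lewis-acidic alkenyldifluoroborane 14, which binds the exocyclic methoxy oxygen of 9 (more basic than the peroxide oxygens) and ionises the C6–OMe bond to the cyclic peroxycarbenium ion 15, paired with the alkenyl(methoxy)difluoroborate. The alkenyl group then passes from boron to C6 through its boron-bearing carbon C7, because attack there puts the developing positive charge on the tertiary C8 β to boron, and loss of boron restores C7=C8 with the (E) geometry kept. The closest known reaction types are the Lewis-acid substitution of cyclic peroxyketals by allylsilanes and silyl enol ethers through peroxycarbenium ions, and the BF3-mediated coupling of alkenyltrifluoroborates with acetals through oxocarbenium ions; their combination on a ketone-derived peroxyketal has not been shown. No ring is closed: the 1,2-dioxane from step 5 is kept, and the step forms the C6–C7 bond that joins the C1–C6 ring half to the C7–C14 chain. The new stereocentre C6 is set by the ring: in the half-chair of 15 the trans C3 arm and C4 ethyl group are both pseudoequatorial, and the nucleophile enters along the axial trajectory that leads directly to a chair, so the dienyl group ends up axial (trans to the C4 ethyl group, cis to the C3 arm) and the C6 ethyl group equatorial, which is (6S). Both C6 epimers of 9 give the same planar ion, so the step is stereoconvergent. The selectivities needed are exocyclic over ring ionisation (secured by the more basic methoxy group), attack through C7 rather than the weaker C11=C12 π bond (secured by the β-boron effect), and addition faster than proton loss from C5 of 15 (secured by pre-forming 14 in excess at low temperature, which also keeps the tertiary allylic C6–O1 bond of 16 from ionising).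

Step 11
Reactants: 16 methyl 2-[(3S,4R,6S)-4,6-diethyl-6-[(1E,4R,5E)-2,4-diethylocta-1,5-dien-1-yl]-1,2-dioxan-3-yl]acetate
Product: 17 2-[(3S,4R,6S)-4,6-diethyl-6-[(1E,4R,5E)-2,4-diethylocta-1,5-dien-1-yl]-1,2-dioxan-3-yl]acetic acid
Conditions: LiOH·H2O (3 equiv), THF/H2O (3:1), 0 °C to rt; cold 0.5 M HCl to pH 3–4
Reagents that add atoms: lithium hydroxide ([Li+].[OH-])
Why: Saponification of the methyl ester at the acyl carbon should be faster at 0 °C than deprotonation at C2 (E1cB ring opening) or at C3 (Kornblum–DeLaMare cleavage); the dialkyl peroxide and both alkenes are inert to hydroxide, and the brief cold acidification spares the C6–O1 bond.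

## Compound list

1 | (E)-pent-2-enal | CC/C=C/C=O | starting material
2 | (3R,4E)-hept-4-en-3-ol | CC/C=C/[C@H](O)CC | intermediate
3 | ethyl (3R,4E)-3-ethylhept-4-enoate | CC/C=C/[C@H](CC)CC(=O)OCC | intermediate
4 | (3R,4E)-3-ethyl-N-methoxy-N-methylhept-4-enamide (Weinreb amide) | CC/C=C/[C@H](CC)CC(=O)N(C)OC | intermediate (not isolated)
5 | (5R,6E)-5-ethylnon-6-en-3-one | CC/C=C/[C@H](CC)CC(=O)CC | intermediate
6 | methyl acrylate | C=CC(=O)OC | starting material
7 | methyl (2E,4R)-4-ethyl-6-oxooct-2-enoate | COC(=O)/C=C/[C@H](CC)CC(=O)CC | intermediate
8 | methyl (2E,4R,6RS)-4-ethyl-6-hydroperoxy-6-methoxyoct-2-enoate (hydroperoxy ketal) | COC(=O)/C=C/[C@H](CC)CC(CC)(OC)OO | intermediate (not isolated)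
9 | methyl 2-[(3S,4R,6RS)-4,6-diethyl-6-methoxy-1,2-dioxan-3-yl]acetate | CCC1(OC)C[C@@H](CC)[C@H](CC(=O)OC)OO1 | intermediate
10 | (3R,4E)-3-ethylhept-4-enal | CC/C=C/[C@H](CC)CC=O | intermediate
11 | (4R,5E)-4-ethyloct-5-en-1-yne | CC/C=C/[C@H](CC)CC#C | intermediate
12 | 2-[(1E,4R,5E)-2,4-diethylocta-1,5-dien-1-yl]-4,4,5,5-tetramethyl-1,3,2-dioxaborolane | CC/C=C/[C@H](CC)C/C(CC)=C/B1OC(C)(C)C(C)(C)O1 | intermediate
13 | potassium trifluoro[(1E,4R,5E)-2,4-diethylocta-1,5-dien-1-yl]borate | CC/C=C/[C@H](CC)C/C(CC)=C/[B-](F)(F)F.[K+] | intermediate
14 | difluoro[(1E,4R,5E)-2,4-diethylocta-1,5-dien-1-yl]borane | CC/C=C/[C@H](CC)C/C(CC)=C/B(F)F | intermediate (not isolated)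
15 | (3S,4R)-4,6-diethyl-3-(2-methoxy-2-oxoethyl)-1,2-dioxan-6-ylium (peroxycarbenium ion, charge shared by C6 and O1) | CC[C+]1C[C@@H](CC)[C@H](CC(=O)OC)OO1 | intermediate (not isolated)
16 | methyl 2-[(3S,4R,6S)-4,6-diethyl-6-[(1E,4R,5E)-2,4-diethylocta-1,5-dien-1-yl]-1,2-dioxan-3-yl]acetate | CC/C=C/[C@H](CC)C/C(=C/[C@]1(CC)C[C@@H](CC)[C@H](CC(=O)OC)OO1)CC | intermediate
17 | 2-[(3S,4R,6S)-4,6-diethyl-6-[(1E,4R,5E)-2,4-diethylocta-1,5-dien-1-yl]-1,2-dioxan-3-yl]acetic acid | CC/C=C/[C@H](CC)C/C(=C/[C@]1(CC)C[C@@H](CC)[C@H](CC(=O)O)OO1)CC | target

## Step count and risk

Total step count: 11. Longest linear sequence: 8 steps (1, 2, 6, 7, 8, 9, 10, 11); the ring half reaches the key step after 5 steps (1, 2, 3, 4, 5).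

**Step 10 (key step, proposed new method).** The most likely failure is proton loss from C5 or from the ethyl CH2 of the peroxycarbenium ion before the alkenyl group arrives, giving an enol peroxide that decomposes. Other possible processes are ring-opening ionisation at C6–O1, a shift of a carbon substituent from C6 to oxygen with O–O cleavage, protodeboronation of the nucleophile, and partial loss of the C7=C8 geometry by rotation in the β-boryl cation. The fallback uses known reaction types only, sets out from 13 and 7, and comes back at 16. Iododeboronation of 13 with NaI and chloramine-T in THF/H2O, with retention, should give (1E,4R,5E)-2,4-diethyl-1-iodoocta-1,5-diene F1. Iodine–lithium exchange (t-BuLi, Et2O, −78 °C), transmetallation with CeCl3 and addition to the ketone of 7 at −78 °C with a cold acidic quench should give the tertiary allylic alcohol methyl (2E,4R,6RS,7E,10R,11E)-4,6,8,10-tetraethyl-6-hydroxytetradeca-2,7,11-trienoate F2. Acid-catalysed perhydrolysis (50% H2O2, cat. H2SO4, Et2O, 0 °C) should give the tertiary allylic hydroperoxide methyl (2E,4R,6RS,7E,10R,11E)-4,6,8,10-tetraethyl-6-hydroperoxytetradeca-2,7,11-trienoate F3. Et2NH in CF3CH2OH should then close the ring to 16 together with its C6 epimer, to be separated by chromatography. This path gives up stereocontrol at C6 and accepts some oxygen transposition to C8, which is why it is the fallback and not the route.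

**Step 5.** The main risk is poor facial selectivity in the 6-exo closure, so that the 3,4-cis epimer forms in quantity. Formation of a gem-dihydroperoxide in the first stage and attack of the ester enolate on the O–O bond (epoxide formation) are secondary risks. The fallback sets out from 7 and comes back at 9. The closure is run as written and the cis epimer methyl 2-[(3R,4R,6RS)-4,6-diethyl-6-methoxy-1,2-dioxan-3-yl]acetate F4 is separated. In a separate operation (DBU, CF3CH2OH/MeCN, rt) F4 is reopened by E1cB elimination to the hydroperoxide anion of 8 and reclosed, so that C3 is set under thermodynamic instead of kinetic control; the all-equatorial 9 should dominate at equilibrium.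

**Step 8.** The alkenylcopper intermediate may be protonated faster than it is ethylated (giving the simple hydroboration product), the boryl copper addition may lose regioselectivity, or the terminal alkyne may be consumed as its acetylide. The fallback sets out from 11 and comes back at 12. Syn-bromoboration (BBr3, CH2Cl2, −78 °C; then pinacol) should give 2-[(1Z,4R,5E)-2-bromo-4-ethylocta-1,5-dien-1-yl]-4,4,5,5-tetramethyl-1,3,2-dioxaborolane F5. Negishi coupling at the C–Br bond (Et2Zn, Pd(P(t-Bu)3)2 cat., THF, rt) with retention should then give 12.

**Step 4.** Turnover may be slow at the internal alkene next to the branched C4, and ruthenium hydride double-bond migration could erode the C4 stereocentre. The fallback sets out from 5 and comes back at 7. Ozonolysis (O3, CH2Cl2/MeOH, −78 °C; Me2S) should give (2R)-2-ethyl-4-oxohexanal F6, used at once to avoid epimerisation, and a Wittig reaction with Ph3P=CHCO2Me (CH2Cl2, rt) on the aldehyde should give 7.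

## Further compounds

F1 | step 10 | (1E,4R,5E)-2,4-diethyl-1-iodoocta-1,5-diene | CC/C=C/[C@H](CC)C/C(CC)=C/I
F2 | step 10 | methyl (2E,4R,6RS,7E,10R,11E)-4,6,8,10-tetraethyl-6-hydroxytetradeca-2,7,11-trienoate | CC/C=C/[C@H](CC)C/C(CC)=C/C(O)(CC)C[C@@H](CC)/C=C/C(=O)OC
F3 | step 10 | methyl (2E,4R,6RS,7E,10R,11E)-4,6,8,10-tetraethyl-6-hydroperoxytetradeca-2,7,11-trienoate | CC/C=C/[C@H](CC)C/C(CC)=C/C(OO)(CC)C[C@@H](CC)/C=C/C(=O)OC
F4 | step 5 | methyl 2-[(3R,4R,6RS)-4,6-diethyl-6-methoxy-1,2-dioxan-3-yl]acetate | CCC1(OC)C[C@@H](CC)[C@@H](CC(=O)OC)OO1
F5 | step 8 | 2-[(1Z,4R,5E)-2-bromo-4-ethylocta-1,5-dien-1-yl]-4,4,5,5-tetramethyl-1,3,2-dioxaborolane | CC/C=C/[C@H](CC)C/C(Br)=C/B1OC(C)(C)C(C)(C)O1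
F6 | step 4 | (2R)-2-ethyl-4-oxohexanal | O=C[C@H](CC)CC(=O)CC
A1 | alternative 1 | methyl (2E,4R,6S,7E,10R,11E)-4,6,8,10-tetraethyl-6-hydroperoxytetradeca-2,7,11-trienoate | CC/C=C/[C@H](CC)C/C(CC)=C/[C@](OO)(CC)C[C@@H](CC)/C=C/C(=O)OC
A2 | alternative 2 | methyl 2-[(3S,6R)-4,6-diethyl-6-[(1E,4R,5E)-2,4-diethylocta-1,5-dien-1-yl]-3,6-dihydro-1,2-dioxin-3-yl]acetate | CC/C=C/[C@H](CC)C/C(=C/[C@]1(CC)C=C(CC)[C@H](CC(=O)OC)OO1)CC
A3 | alternative 3 | (3S,5R,6RS)-3,5-diethyl-3-[(1E,4R,5E)-2,4-diethylocta-1,5-dien-1-yl]-6-methoxy-1,2-dioxane | CC/C=C/[C@H](CC)C/C(=C/[C@]1(CC)C[C@@H](CC)C(OC)OO1)CC
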